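**Retrosynthetic overview**
1. Target ⇐ hydroboration of a C14 exocyclic methylene plus oxidation of C–B and a C21–Si bond ⇐ tetracyclic C14 ketone with C9=C10.
2. Ring B (cyclopentene) ⇐ vinylcyclopropane–cyclopentene rearrangement of a C10 spiro-cyclopropane; ring A (cyclopentenone) ⇐ intramolecular aldol condensation of a C9/C14 1,4-diketone.
3. Piperidine ⇐ intramolecular Mannich closure C1–C8 onto the C9 ketone by an iminium ion made by oxidising one N-methyl of a CH2NMe2 group (C1 starts as an N-methyl carbon).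
4. Cycloheptanone with quaternary C5 and C6 ⇐ Stork–Danheiser transposition, then anti conjugate addition/enolate allylation, on the aminomethylated vinylogous ester of cycloheptane-1,3-dione; side chain from methyl (S)-3-hydroxypentanoate.
5. Ring order: seven-membered carbocycle (bought) → piperidine → ring A → ring B.

Assumption 1: the nitrogen ring of this seco-Daphniphyllum-type base is presumed to close in Nature by attack of a C8 enol/olefin on an iminium ion (Mannich/aza-Prins type) and the five-membered carbocycles by aldol-type closures.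
Assumption 2: which enantiomer of dibenzoyltartaric acid crystallises the (7S) salt in step 6 must be found by experiment.
Atom labels (Daphniphyllum convention): N–C1–C8; C8–C5–C6–C7–N; C6–C12–C11–C10=C9–C8; C9–C15–C16–C17–C10 (ring B); C15–C14–C13–C8 (ring A); C21 on C5; C22 on C14; side chain C5–C4–C3–C2(OH)–CH2CH3.

**Step 1**
Reactants: 1 methyl (3S)-3-hydroxypentanoate
Product: 2 methyl (3S)-3-[(tert-butyldiphenylsilyl)oxy]pentanoate
Conditions: t-BuPh2SiCl, imidazole, DMF, 25 °C
Reagents that add atoms: tert-butyl(chloro)diphenylsilane, CC(C)(C)[Si](Cl)(c1ccccc1)c1ccccc1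
Why: Imidazole-promoted silyl ether formation protects the secondary alcohol; the C2 stereocentre comes from the purchased hydroxy ester and is not touched.

**Step 2**
Reactants: 2 methyl (3S)-3-[(tert-butyldiphenylsilyl)oxy]pentanoate
Product: 3 (3S)-3-[(tert-butyldiphenylsilyl)oxy]pentan-1-ol
Conditions: LiAlH4, Et2O, 0 °C
Reagents that add atoms: none
Why: Hydride reduction of the ester to the primary alcohol leaves the silyl ether and the stereocentre intact.

**Step 3**
Reactants: 3 (3S)-3-[(tert-butyldiphenylsilyl)oxy]pentan-1-ol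
Product: 4 tert-butyl{[(3S)-1-iodopentan-3-yl]oxy}diphenylsilane
Conditions: I2, PPh3, imidazole, CH2Cl2, 0 → 25 °C
Reagents that add atoms: iodine, II
Why: Appel-type iodination converts the primary alcohol into the iodide by SN2 at the unhindered CH2.

**Step 4**
Reactants: 5 cycloheptane-1,3-dione
Product: 6 3-(2-methylpropoxy)cyclohept-2-en-1-one
Conditions: i-BuOH, TsOH·H2O (cat.), toluene, reflux, Dean–Stark
Reagents that add atoms: 2-methylpropan-1-ol, CC(C)CO
Why: Acid-catalysed O-alkylation of the enolised 1,3-dione (vinylogous ester formation) is driven by azeotropic removal of water.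

**Step 5**
Reactants: 6 3-(2-methylpropoxy)cyclohept-2-en-1-one; 7 N,N-dimethylmethaniminium iodide (Eschenmoser's salt)
Product: 8 racemic 7-[(dimethylamino)methyl]-3-(2-methylpropoxy)cyclohept-2-en-1-one
Conditions: LiN(i-Pr)2, THF, −78 °C; then 7, −78 → 0 °C
Reagents that add atoms: none
Why: Kinetic deprotonation of the vinylogous ester occurs only at the α′ CH2, and the enolate is aminomethylated by the preformed iminium salt (Mannich reaction) to give the racemic Mannich base.

**Step 6**
Reactants: 8 racemic 7-[(dimethylamino)methyl]-3-(2-methylpropoxy)cyclohept-2-en-1-one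
Product: 9 (7S)-7-[(dimethylamino)methyl]-3-(2-methylpropoxy)cyclohept-2-en-1-one
Conditions: O,O′-dibenzoyltartaric acid (1 equiv, the enantiomer that crystallises the 7S salt), i-BuOH/EtOAc, 50 → 20 °C, slurry 48 h; filter; aq. K2CO3
Reagents that add atoms: none
Why: Crystallisation-induced dynamic resolution: the stereocentre is α to the carbonyl of a β-amino ketone and epimerises in solution through the enol while the less soluble diastereomeric salt crystallises, which fixes the future C6.

**Step 7**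
Reactants: 4 tert-butyl{[(3S)-1-iodopentan-3-yl]oxy}diphenylsilane; 9 (7S)-7-[(dimethylamino)methyl]-3-(2-methylpropoxy)cyclohept-2-en-1-one
Product: 12 (4R)-4-[(dimethylamino)methyl]-3-{(3S)-3-[(tert-butyldiphenylsilyl)oxy]pentyl}cyclohept-2-en-1-one, via Grignard reagent 10 (not isolated), via tertiary alcohol 11 (not isolated)
Conditions: Mg, THF, 35 °C; CeCl3, THF, −78 °C; 9, −78 → 0 °C; 10% aq. HCl, THF, 50 °C
Reagents that add atoms: none
Why: Stork–Danheiser enone transposition: the organocerium species adds 1,2 to the vinylogous ester carbonyl, and acid hydrolysis of the enol ether with loss of water gives the 3-alkyl enone, carrying C2 and C6 through unchanged.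

**Step 8**
Reactants: 12 (4R)-4-[(dimethylamino)methyl]-3-{(3S)-3-[(tert-butyldiphenylsilyl)oxy]pentyl}cyclohept-2-en-1-one; 13 benzyl(chloromethyl)dimethylsilane; 14 3-bromo-2-methylprop-1-ene
Product: 17 (3S,4R)-3-[(benzyldimethylsilyl)methyl]-4-[(dimethylamino)methyl]-2-(2-methylprop-2-en-1-yl)-3-{(3S)-3-[(tert-butyldiphenylsilyl)oxy]pentyl}cycloheptan-1-one (both C2 epimers), via silylmethyl Grignard reagent 15 (not isolated), via trimethylsilyl enol ether 16 (not isolated)
Conditions: 13, Mg, THF; 12, CuBr·SMe2 (20 mol %), Me3SiCl, THF, −78 → −30 °C; MeLi, THF, 0 °C; 14, DMPU, −78 → 0 °C; aq. NH4Cl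
Reagents that add atoms: none
Why: Copper-catalysed, Me3SiCl-accelerated conjugate addition creates the quaternary C5 with the silylmethyl group (the masked C21 hydroxymethyl) entering anti to the neighbouring aminomethyl group on C6 (1,2-induction in a 4-substituted cycloalkenone); the regiodefined enolate released from the silyl enol ether is then C-allylated at C8, whose configuration does not matter because it is planar again in step 9.

**Step 9**
Reactants: 17 (3S,4R)-3-[(benzyldimethylsilyl)methyl]-4-[(dimethylamino)methyl]-2-(2-methylprop-2-en-1-yl)-3-{(3S)-3-[(tert-butyldiphenylsilyl)oxy]pentyl}cycloheptan-1-one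
Product: 20 (1S,6R,10S)-10-[(benzyldimethylsilyl)methyl]-8-methyl-1-(2-methylprop-2-en-1-yl)-10-{(3S)-3-[(tert-butyldiphenylsilyl)oxy]pentyl}-8-azabicyclo[4.3.1]decan-2-one, via amine N-oxide 18 (not isolated), via iminium trifluoroacetate 19 (not isolated)
Conditions: mCPBA (1.05 equiv), CH2Cl2, −20 °C; (CF3CO)2O, −78 → 0 °C; MeCN, 60 °C; aq. NaHCO3
Reagents that add atoms: none
Why: The Polonovski–Potier reaction of the N-oxide unmasks an N-methyleneiminium ion from one N-methyl group, and the enol of the C9 ketone closes the piperidine by an intramolecular Mannich reaction at C8, the only carbon it can reach through a six-membered ring; the one-carbon bridge forces the new C1–C8 bond cis to C6–C7, which sets the quaternary C8 relative to C5 and C6.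

**Step 10**
Reactants: 20 (1S,6R,10S)-10-[(benzyldimethylsilyl)methyl]-8-methyl-1-(2-methylprop-2-en-1-yl)-10-{(3S)-3-[(tert-butyldiphenylsilyl)oxy]pentyl}-8-azabicyclo[4.3.1]decan-2-one; 21 1,3,2-dioxathiolane 2,2-dioxide (ethylene sulfate)
Product: 23 C10 spiro-cyclopropane of 20 (cyclopropane carbons are C16 and C17; 5S,6R,8S), via lithium alkyl sulfate 22 (not isolated)
Conditions: LiN(i-Pr)2 (1.1 equiv), THF, −78 °C; 21, −78 → 0 °C; LiN(i-Pr)2 (1.3 equiv), −78 → 25 °C
Reagents that add atoms: none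
Why: Double alkylation of the only enolisable position (C10) by the cyclic sulfate (enolate alkylation, then 3-exo-tet closure) gives the spiro-cyclopropane, which brings in C16 and C17 and blocks C10 for the aldol step.

**Step 11**
Reactants: 23 C10 spiro-cyclopropane of 20
Product: 25 ring A enone (C14 ketone conjugated to C15=C9, C10 spiro-cyclopropane; 5S,6R,8S), via methyl ketone 24 (not isolated)
Conditions: CF3CO2H (1.1 equiv), O3, CH2Cl2/MeOH, −78 °C; Me2S; KOH, MeOH, 60 °C
Reagents that add atoms: ozone, O=[O+][O-]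
Why: Ozonolysis of the 1,1-disubstituted alkene (amine masked as its salt) gives the C14 methyl ketone, whose CH3 enolate can only attack C9 in the intramolecular aldol condensation of the 1,4-diketone, closing cyclopentenone ring A.

**Step 12**
Reactants: 25 ring A enone
Product: 27 tetracyclic β,γ-unsaturated ketone (C14 ketone, C9=C10, ring B closed; 2S,5S,6R,8S,15R), via potassium dienolate 26 (not isolated)
Conditions: Ni(cod)2 (10 mol %), 1,3-bis(2,6-diisopropylphenyl)imidazol-2-ylidene (10 mol %), toluene, 80 °C; KOt-Bu (1.5 equiv), THF, 0 °C; AcOH, −78 °C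
Reagents that add atoms: none
Why: The nickel-catalysed vinylcyclopropane–cyclopentene rearrangement (zerovalent nickel inserts into the cyclopropane bond allylic to the enone, then reductive elimination) closes ring B and moves the olefin to C9=C10; deprotonation to the extended dienolate and kinetic α-protonation from the face of the C1 bridge, opposite the silylmethyl group on C5, then sets C15.

**Step 13**
Reactants: 27 tetracyclic β,γ-unsaturated ketone
Product: 28 C14 exocyclic methylene compound (2S,5S,6R,8S,15S)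
Conditions: (C5H5)2Ti(CH3)2 (3 equiv), toluene/THF, 65 °C, dark
Reagents that add atoms: dimethyltitanocene, C[Ti](C)(C1C=CC=C1)C1C=CC=C1
Why: Petasis methylenation is non-basic, so the epimerisable, conjugation-prone ketone is converted into the alkene (C22) without loss of the C15 configuration or the olefin position.

**Step 14**
Reactants: 28 C14 exocyclic methylene compound
Product: 30 target CNP0221997.1 (2S,5S,6R,8S,14S,15S), via alkylborane 29 (not isolated)
Conditions: 9-BBN-H (3 equiv), THF, 0 → 25 °C; Bu4NF, THF, 25 °C; KHCO3, 30% H2O2, MeOH, 45 °C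
Reagents that add atoms: hydrogen peroxide, OO
Why: Anti-Markovnikov hydroboration of the 1,1-disubstituted alkene from the convex face, anti to the ring B carbon C16 on C15, puts H on C14 and leaves C22 cis to C16 (the tetrasubstituted C9=C10 is inert); one fluoride/peroxide work-up then oxidises C–B and C–Si to C–OH (organoborane and Tamao–Fleming oxidation of the benzyldimethylsilyl group) and removes the silyl ether, the amine being largely protonated at bicarbonate pH.

**Compound list**
1 | methyl (3S)-3-hydroxypentanoate | CC[C@H](O)CC(=O)OC | starting material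
2 | methyl (3S)-3-[(tert-butyldiphenylsilyl)oxy]pentanoate | CC[C@H](O[Si](c1ccccc1)(c1ccccc1)C(C)(C)C)CC(=O)OC | intermediate
3 | (3S)-3-[(tert-butyldiphenylsilyl)oxy]pentan-1-ol | CC[C@H](O[Si](c1ccccc1)(c1ccccc1)C(C)(C)C)CCO | intermediate
4 | tert-butyl{[(3S)-1-iodopentan-3-yl]oxy}diphenylsilane | CC[C@H](O[Si](c1ccccc1)(c1ccccc1)C(C)(C)C)CCI | intermediate
5 | cycloheptane-1,3-dione | O=C1CCCCC(=O)C1 | starting material
6 | 3-(2-methylpropoxy)cyclohept-2-en-1-one | CC(C)COC1=CC(=O)CCCC1 | intermediate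
7 | N,N-dimethylmethaniminium iodide (Eschenmoser's salt) | C=[N+](C)C.[I-] | starting material
8 | racemic 7-[(dimethylamino)methyl]-3-(2-methylpropoxy)cyclohept-2-en-1-one | CC(C)COC1=CC(=O)C(CN(C)C)CCC1 | intermediate
9 | (7S)-7-[(dimethylamino)methyl]-3-(2-methylpropoxy)cyclohept-2-en-1-one | CC(C)COC1=CC(=O)[C@H](CN(C)C)CCC1 | intermediate
10 | {(3S)-3-[(tert-butyldiphenylsilyl)oxy]pentyl}magnesium iodide | CC[C@H](O[Si](c1ccccc1)(c1ccccc1)C(C)(C)C)CC[Mg]I | intermediate
11 | (7S)-7-[(dimethylamino)methyl]-1-{(3S)-3-[(tert-butyldiphenylsilyl)oxy]pentyl}-3-(2-methylpropoxy)cyclohept-2-en-1-ol (C1 epimers) | CC[C@H](O[Si](c1ccccc1)(c1ccccc1)C(C)(C)C)CCC1(O)C=C(OCC(C)C)CCC[C@H]1CN(C)C | intermediate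
12 | (4R)-4-[(dimethylamino)methyl]-3-{(3S)-3-[(tert-butyldiphenylsilyl)oxy]pentyl}cyclohept-2-en-1-one | CC[C@H](O[Si](c1ccccc1)(c1ccccc1)C(C)(C)C)CCC1=CC(=O)CCC[C@H]1CN(C)C | intermediate
13 | benzyl(chloromethyl)dimethylsilane | ClC[Si](C)(C)Cc1ccccc1 | starting material
14 | 3-bromo-2-methylprop-1-ene | CC(=C)CBr | starting material
15 | [(benzyldimethylsilyl)methyl]magnesium chloride | Cl[Mg]C[Si](C)(C)Cc1ccccc1 | intermediate
16 | trimethylsilyl enol ether of the conjugate adduct: {[(3S,4R)-3-[(benzyldimethylsilyl)methyl]-4-[(dimethylamino)methyl]-3-{(3S)-3-[(tert-butyldiphenylsilyl)oxy]pentyl}cyclohept-1-en-1-yl]oxy}trimethylsilane | CC[C@H](O[Si](c1ccccc1)(c1ccccc1)C(C)(C)C)CC[C@]1(C[Si](C)(C)Cc2ccccc2)[C@H](CN(C)C)CCCC(O[Si](C)(C)C)=C1 | intermediate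
17 | (3S,4R)-3-[(benzyldimethylsilyl)methyl]-4-[(dimethylamino)methyl]-2-(2-methylprop-2-en-1-yl)-3-{(3S)-3-[(tert-butyldiphenylsilyl)oxy]pentyl}cycloheptan-1-one (C2 epimers) | CC[C@H](O[Si](c1ccccc1)(c1ccccc1)C(C)(C)C)CC[C@]1(C[Si](C)(C)Cc2ccccc2)[C@H](CN(C)C)CCCC(=O)C1CC(C)=C | intermediate
18 | N-oxide of 17 (N,N-dimethylamine oxide on C7) | CC[C@H](O[Si](c1ccccc1)(c1ccccc1)C(C)(C)C)CC[C@]1(C[Si](C)(C)Cc2ccccc2)[C@H](C[N+](C)(C)[O-])CCCC(=O)C1CC(C)=C | intermediate
19 | N-methyl-N-methylideneiminium trifluoroacetate derived from 17 | CC[C@H](O[Si](c1ccccc1)(c1ccccc1)C(C)(C)C)CC[C@]1(C[Si](C)(C)Cc2ccccc2)[C@H](C[N+](C)=C)CCCC(=O)C1CC(C)=C.[O-]C(=O)C(F)(F)F | intermediate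
20 | (1S,6R,10S)-10-[(benzyldimethylsilyl)methyl]-8-methyl-1-(2-methylprop-2-en-1-yl)-10-{(3S)-3-[(tert-butyldiphenylsilyl)oxy]pentyl}-8-azabicyclo[4.3.1]decan-2-one | CC[C@H](O[Si](c1ccccc1)(c1ccccc1)C(C)(C)C)CC[C@]1(C[Si](C)(C)Cc3ccccc3)[C@H]2CCCC(=O)[C@]1(CC(C)=C)CN(C)C2 | intermediate
21 | 1,3,2-dioxathiolane 2,2-dioxide (ethylene sulfate) | O=S1(=O)OCCO1 | starting material
22 | lithium 2-(2-oxo-8-azabicyclo[4.3.1]decan-3-yl)ethyl sulfate derived from 20 (C10 mono-alkylated) | CC[C@H](O[Si](c1ccccc1)(c1ccccc1)C(C)(C)C)CC[C@]1(C[Si](C)(C)Cc3ccccc3)[C@H]2CCC(CCOS(=O)(=O)[O-])C(=O)[C@]1(CC(C)=C)CN(C)C2.[Li+] | intermediate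
23 | C10 spiro-cyclopropane of 20 (5S,6R,8S) | CC[C@H](O[Si](c1ccccc1)(c1ccccc1)C(C)(C)C)CC[C@]1(C[Si](C)(C)Cc3ccccc3)[C@H]2CCC3(CC3)C(=O)[C@]1(CC(C)=C)CN(C)C2 | intermediate
24 | 1,4-diketone: 23 with the 2-methylallyl group cleaved to 2-oxopropyl | CC[C@H](O[Si](c1ccccc1)(c1ccccc1)C(C)(C)C)CC[C@]1(C[Si](C)(C)Cc3ccccc3)[C@H]2CCC3(CC3)C(=O)[C@]1(CC(C)=O)CN(C)C2 | intermediate
25 | ring A enone: azabicyclo[4.3.1]decane fused at C8–C9 to a cyclopent-2-enone (C14=O, C15=C9), C10 spiro-cyclopropane (5S,6R,8S) | CC[C@H](O[Si](c1ccccc1)(c1ccccc1)C(C)(C)C)CC[C@]1(C[Si](C)(C)Cc3ccccc3)[C@H]2CCC3(CC3)C4=CC(=O)C[C@]41CN(C)C2 | intermediate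
26 | potassium dienolate of 27 (O–C14=C15–C9=C10) | CC[C@H](O[Si](c1ccccc1)(c1ccccc1)C(C)(C)C)CC[C@]1(C[Si](C)(C)Cc3ccccc3)[C@H]2CCC3=C4C(CC3)=C([O-])C[C@]41CN(C)C2.[K+] | intermediate
27 | tetracyclic ketone: target skeleton with C14=O, C21 as CH2SiMe2Bn, O2 as silyl ether (2S,5S,6R,8S,15R) | CC[C@H](O[Si](c1ccccc1)(c1ccccc1)C(C)(C)C)CC[C@]1(C[Si](C)(C)Cc3ccccc3)[C@H]2CCC3=C4[C@@H](CC3)C(=O)C[C@]41CN(C)C2 | intermediate
28 | C14 methylidene analogue of 27 (2S,5S,6R,8S,15S) | CC[C@H](O[Si](c1ccccc1)(c1ccccc1)C(C)(C)C)CC[C@]1(C[Si](C)(C)Cc3ccccc3)[C@H]2CCC3=C4[C@@H](CC3)C(=C)C[C@]41CN(C)C2 | intermediate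
29 | B-alkyl-9-borabicyclo[3.3.1]nonane with boron on C22 (2S,5S,6R,8S,14S,15S) | CC[C@H](O[Si](c1ccccc1)(c1ccccc1)C(C)(C)C)CC[C@]1(C[Si](C)(C)Cc3ccccc3)[C@H]2CCC3=C4[C@@H](CC3)[C@@H](CB5C6CCCC5CCC6)C[C@]41CN(C)C2 | intermediate
30 | CNP0221997.1 (2S,5S,6R,8S,14S,15S) | CC[C@H](O)CC[C@]1(CO)[C@H]2CCC3=C4[C@@H](CC3)[C@@H](CO)C[C@]41CN(C)C2 | target

**Step count**
Total: 14 steps. Longest linear sequence: 11 steps (5 → 30 through steps 4–14; the side-chain branch 1 → 30 through steps 1–3 and 7–14 is also 11).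

**Steps most likely to fail**

Step 9 (oxidative Mannich closure). The enol must form at a hindered carbon next to the quaternary C5, and the iminium ion may hydrolyse first. The fallback sets out from 17 and comes back at 20. The N-oxide of 17 is cleaved with FeSO4·7H2O (iron-mediated Polonovski N-demethylation) to the secondary amine (3S,4R)-3-[(benzyldimethylsilyl)methyl]-4-[(methylamino)methyl]-2-(2-methylprop-2-en-1-yl)-3-{(3S)-3-[(tert-butyldiphenylsilyl)oxy]pentyl}cycloheptan-1-one F6. Heating F6 with paraformaldehyde and camphorsulfonic acid in MeCN at 80 °C over molecular sieves then runs the closure as a reversible three-component Mannich reaction. The iminium ion is re-formed from external formaldehyde until the C8 enol captures it, giving 20.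

Step 12 (ring B and C15). The nickel catalyst may be slowed by the amine and the hindered trisubstituted enone olefin, and the facial selectivity of the protonation is only moderate. The fallback sets out from 25 and comes back at 27. MgI2 in MeCN at 60 °C opens the cyclopropane by vinylogous homoconjugate attack of iodide and gives, after aqueous work-up, the 2-iodoethyl enone F7 (25 with C10 bearing H and CH2CH2I). KOt-Bu in THF then forms the extended dienolate, which closes ring B by intramolecular C-alkylation at C15 (attack through C10 only regenerates 25). The same cold AcOH quench delivers 27 by way of 26.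

Step 6 (dynamic resolution). Crystallisation and epimerisation rates cannot be predicted. The fallback sets out from 5 and comes back at 12, taking the absolute configuration from an auxiliary. The dione is converted with ethylene glycol/TsOH into the monoketal 1,4-dioxaspiro[4.6]undecan-7-one F1 and condensed with (2S)-2-(methoxymethyl)pyrrolidin-1-amine to the hydrazone F2. Deprotonation with LiN(i-Pr)2 on the side away from the ketal and reaction with 7 gives the aminomethylated hydrazone F3 under Enders-type auxiliary control (the antipodal auxiliary is used if the sense proves opposite). Two-phase oxalic acid cleavage releases the ketone (8S)-8-[(dimethylamino)methyl]-1,4-dioxaspiro[4.6]undecan-7-one F4. Addition of 10 with CeCl3 gives the tertiary alcohol F5, and warm aqueous HCl removes the ketal and dehydrates to 12.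

**Further compounds**
F1 | step 6 | 1,4-dioxaspiro[4.6]undecan-7-one | O=C1CCCCC2(C1)OCCO2
F2 | step 6 | (2S)-N-(1,4-dioxaspiro[4.6]undecan-7-ylidene)-2-(methoxymethyl)pyrrolidin-1-amine | COC[C@@H]1CCCN1N=C1CCCCC2(C1)OCCO2
F3 | step 6 | (2S)-N-{(8S)-8-[(dimethylamino)methyl]-1,4-dioxaspiro[4.6]undecan-7-ylidene}-2-(methoxymethyl)pyrrolidin-1-amine | COC[C@@H]1CCCN1N=C1[C@H](CN(C)C)CCCC2(C1)OCCO2
F4 | step 6 | (8S)-8-[(dimethylamino)methyl]-1,4-dioxaspiro[4.6]undecan-7-one | O=C1[C@H](CN(C)C)CCCC2(C1)OCCO2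
F5 | step 6 | (8S)-8-[(dimethylamino)methyl]-7-{(3S)-3-[(tert-butyldiphenylsilyl)oxy]pentyl}-1,4-dioxaspiro[4.6]undecan-7-ol (C7 epimers) | CC[C@H](O[Si](c1ccccc1)(c1ccccc1)C(C)(C)C)CCC1(O)CC2(CCC[C@H]1CN(C)C)OCCO2
F6 | step 9 | (3S,4R)-3-[(benzyldimethylsilyl)methyl]-4-[(methylamino)methyl]-2-(2-methylprop-2-en-1-yl)-3-{(3S)-3-[(tert-butyldiphenylsilyl)oxy]pentyl}cycloheptan-1-one | CC[C@H](O[Si](c1ccccc1)(c1ccccc1)C(C)(C)C)CC[C@]1(C[Si](C)(C)Cc2ccccc2)[C@H](CNC)CCCC(=O)C1CC(C)=C
F7 | step 12 | 2-iodoethyl enone: 25 with the cyclopropane opened to C10–H and C10–CH2CH2I (C10 epimers) | CC[C@H](O[Si](c1ccccc1)(c1ccccc1)C(C)(C)C)CC[C@]1(C[Si](C)(C)Cc3ccccc3)[C@H]2CCC(CCI)C4=CC(=O)C[C@]41CN(C)C2
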